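**Plan**

- Labels: ring A is the central resorcinol-type ring, ring B the dioxygenated benzo ring, furan 1 the dihydrofuran carrying the 4-hydroxyphenyl group, furan 2 the one carrying the 2,4- and 3,5-dihydroxyphenyl groups. Locants 1–11 are those of 10,11-dihydro-5H-dibenzo[a,d][7]annulene (C-5 shared by the seven-membered ring and furan 1, C-11 = CH(aryl), O-6 and O-8 on ring A); C-2' is the O–CH(aryl) carbon of furan 1; C-2''/C-3'' are the O–CH(aryl) and CH(aryl) carbons of furan 2.
- Cuts, target backwards: nine O–H to O–CH3; furan 2 at C-3''–C-2'' (carbene C–H insertion), then O-8–CH2 (ether), C-3''–aryl (Grignard) and C-9–C-3'' (formylation); furan 1 at C-5–C-2' (carbene C–H insertion) and O-6–CH2; the seven-membered ring at C-5–C-5a (Friedel–Crafts acylation); ring A at C-9a–C-10 (decarboxylative arylation); the 2,4-dioxygenated aryl at C-11 (conjugate addition).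
- Forward: ring B cinnamate → C-11 by aryl conjugate addition → ring A joined to the two-carbon chain → seven-membered ketone → furan 1 → furan 2 → demethylation.
- Feature behind the key step: C-5, the CH shared by the seven-membered ring and furan 1, is a diarylmethine whose ring A neighbour C-5a lies next to the oxygen-bearing C-6; as a carbene it sits 1,5 to the C–H bonds of a benzyl ether on O-6.
- Stereochemistry: C-11 from a chiral diene–rhodium catalyst; C-5 and C-3'' each from Rh2(PTAD)4; C-2' and C-2'' by acid equilibration to the trans dihydrofurans.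

Key step: step 11

Assumption: compounds 1, 2, 4, 7, 8, 11, 17, 25 and 27 (as a THF solution) are bought; 1 is otherwise one Vilsmeier formylation away from methyl 3,5-dimethoxybenzoate.
Assumption: the antipode of the diene ligand (step 2) is that expected by analogy with simpler substrates; if a trial run shows the opposite sense, the mirror-image catalyst is used. The Rh2(PTAD)4 antipode needed in each of steps 11 and 17 is assigned by a trial run.

**Route**

Step 1
Reactants: 1 methyl 2-formyl-3,5-dimethoxybenzoate; 2 tert-butyl (triphenylphosphoranylidene)acetate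
Product: 3 methyl 2-[(1E)-3-tert-butoxy-3-oxoprop-1-en-1-yl]-3,5-dimethoxybenzoate
Conditions: PhMe, 80 °C
Reagents that add atoms: none
Why: Wittig olefination with a stabilised ylide should give the (E)-enoate, and the neighbouring methyl ester is too hindered and too unreactive to compete with the aldehyde.

Step 2
Reactants: 3 methyl 2-[(1E)-3-tert-butoxy-3-oxoprop-1-en-1-yl]-3,5-dimethoxybenzoate; 4 (2,4-dimethoxyphenyl)boronic acid
Product: 5 methyl 2-[(1R)-3-tert-butoxy-1-(2,4-dimethoxyphenyl)-3-oxopropyl]-3,5-dimethoxybenzoate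
Conditions: 4 (3 equiv), [RhCl(C2H4)2]2 (2.5 mol%), (1S,4S)-2,5-diphenylbicyclo[2.2.2]octa-2,5-diene (5.5 mol%), KOH (0.3 equiv), 1,4-dioxane/H2O (10:1), 50 °C
Reagents that add atoms: none
Why: Rhodium-catalysed asymmetric conjugate addition of an arylboronic acid (Hayashi–Miyaura reaction): the aryl–rhodium species formed by transmetalation adds across the enoate from the face left open by the chiral diene, which sets C-11 as (R), tert-butyl cinnamates being standard acceptors for this catalyst class although the two ortho substituents will slow the insertion.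

Step 3
Reactants: 5 methyl 2-[(1R)-3-tert-butoxy-1-(2,4-dimethoxyphenyl)-3-oxopropyl]-3,5-dimethoxybenzoate
Product: 6 (3R)-3-(2,4-dimethoxyphenyl)-3-[2,4-dimethoxy-6-(methoxycarbonyl)phenyl]propanoic acid
Conditions: CF3CO2H/CH2Cl2 (1:4), 0 °C → rt
Reagents that add atoms: none
Why: Acidolysis of the tert-butyl ester by alkyl–oxygen cleavage releases isobutene and frees only the aliphatic acid, since methyl esters and aryl methyl ethers are stable to CF3CO2H.

Step 4
Reactants: 7 1,3-di(propan-2-yloxy)benzene; 8 bis(pinacolato)diboron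
Product: 10 [3,5-di(propan-2-yloxy)phenyl]boronic acid, via pinacol boronate 9 (not isolated)
Conditions: [Ir(OMe)(cod)]2 (1.5 mol%), 4,4'-di-tert-butyl-2,2'-bipyridine (3 mol%), THF, 80 °C; then NaIO4, 1 M HCl, THF/H2O, rt
Reagents that add atoms: water, O
Why: Sterically controlled iridium-catalysed C–H borylation (Hartwig–Miyaura) takes place at the only ring C–H that has no ortho isopropoxy group, and periodate then cleaves the pinacol of 9 so that the free boronic acid needed in step 5 is obtained in one flask.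

Step 5
Reactants: 6 (3R)-3-(2,4-dimethoxyphenyl)-3-[2,4-dimethoxy-6-(methoxycarbonyl)phenyl]propanoic acid; 10 [3,5-di(propan-2-yloxy)phenyl]boronic acid; 11 N-hydroxytetrachlorophthalimide
Product: 13 methyl 2-[(1R)-1-(2,4-dimethoxyphenyl)-2-[3,5-di(propan-2-yloxy)phenyl]ethyl]-3,5-dimethoxybenzoate, via redox-active ester 12 (not isolated)
Conditions: 11, N,N'-diisopropylcarbodiimide, DMAP (cat.), CH2Cl2, rt; evaporate; then 10 (3 equiv), NiCl2·6H2O (20 mol%), 4,7-diphenyl-1,10-phenanthroline (22 mol%), Et3N, 1,4-dioxane/DMF (10:1), 75 °C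
Reagents that add atoms: none
Why: Nickel-catalysed decarboxylative Suzuki-type coupling of a redox-active ester: electron transfer from low-valent nickel to ester 12 expels CO2 and the phthalimide anion, and the primary alkyl radical is captured by the aryl–nickel species formed from 10 and coupled by reductive elimination, which joins ring A to C-10 without touching the adjacent C-11 centre.

Step 6
Reactants: 13 methyl 2-[(1R)-1-(2,4-dimethoxyphenyl)-2-[3,5-di(propan-2-yloxy)phenyl]ethyl]-3,5-dimethoxybenzoate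
Product: 14 2-[(1R)-1-(2,4-dimethoxyphenyl)-2-[3,5-di(propan-2-yloxy)phenyl]ethyl]-3,5-dimethoxybenzoic acid
Conditions: LiOH·H2O, THF/MeOH/H2O, 65 °C; then 1 M HCl
Reagents that add atoms: lithium hydroxide, [Li+].[OH-]
Why: Saponification of the one remaining ester, which has a single ortho substituent and should yield to hot aqueous hydroxide, while C-11 carries no acidic hydrogen.

Step 7
Reactants: 14 2-[(1R)-1-(2,4-dimethoxyphenyl)-2-[3,5-di(propan-2-yloxy)phenyl]ethyl]-3,5-dimethoxybenzoic acid
Product: 15 (11R)-11-(2,4-dimethoxyphenyl)-1,3-dimethoxy-6,8-di(propan-2-yloxy)-10,11-dihydro-5H-dibenzo[a,d][7]annulen-5-one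
Conditions: (CF3CO)2O, CH2Cl2, 0 °C → rt
Reagents that add atoms: none
Why: Intramolecular Friedel–Crafts acylation through the mixed trifluoroacetic anhydride: the acylium attacks ring A ortho to the CH2 group, a position ortho and para to the two isopropoxy groups and the same on either side by symmetry, so the seven-membered ketone should form in preference to a six-membered one on the 2,4-dimethoxyphenyl ring, whose only free ortho carbon is meta to both methoxy groups.

Step 8
Reactants: 15 (11R)-11-(2,4-dimethoxyphenyl)-1,3-dimethoxy-6,8-di(propan-2-yloxy)-10,11-dihydro-5H-dibenzo[a,d][7]annulen-5-one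
Product: 16 (11R)-11-(2,4-dimethoxyphenyl)-6-hydroxy-1,3-dimethoxy-8-(propan-2-yloxy)-10,11-dihydro-5H-dibenzo[a,d][7]annulen-5-one
Conditions: BCl3 (1.1 equiv), CH2Cl2, −78 °C; then H2O
Reagents that add atoms: none
Why: Chelation-controlled ether cleavage: BCl3 bound to the ketone oxygen is held next to the peri isopropoxy group on C-6, so one equivalent at −78 °C should remove this group alone and leave the 8-isopropyl and all methyl ethers.

Step 9
Reactants: 16 (11R)-11-(2,4-dimethoxyphenyl)-6-hydroxy-1,3-dimethoxy-8-(propan-2-yloxy)-10,11-dihydro-5H-dibenzo[a,d][7]annulen-5-one; 17 4-methoxybenzyl chloride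
Product: 18 (11R)-11-(2,4-dimethoxyphenyl)-1,3-dimethoxy-6-[(4-methoxyphenyl)methoxy]-8-(propan-2-yloxy)-10,11-dihydro-5H-dibenzo[a,d][7]annulen-5-one
Conditions: K2CO3, Bu4NI (cat.), DMF, 60 °C
Reagents that add atoms: none
Why: Williamson etherification of the hydrogen-bonded phenol places the benzylic CH2 of a 4-methoxybenzyl ether five atoms from the ketone carbon, as the key step requires.

Step 10
Reactants: 18 (11R)-11-(2,4-dimethoxyphenyl)-1,3-dimethoxy-6-[(4-methoxyphenyl)methoxy]-8-(propan-2-yloxy)-10,11-dihydro-5H-dibenzo[a,d][7]annulen-5-one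
Product: 19 (11R)-11-(2,4-dimethoxyphenyl)-5-hydrazinylidene-1,3-dimethoxy-6-[(4-methoxyphenyl)methoxy]-8-(propan-2-yloxy)-10,11-dihydro-5H-dibenzo[a,d][7]annulene
Conditions: N2H4·H2O (excess), AcOH (cat.), EtOH, 100 °C (sealed tube)
Reagents that add atoms: hydrazine (as the hydrate), NN
Why: Condensation of the diaryl ketone with excess hydrazine under mild acid catalysis gives the N-unsubstituted hydrazone, the usual entry to diaryldiazomethanes, and the ethers are inert to it.

Step 11
Reactants: 19 (11R)-11-(2,4-dimethoxyphenyl)-5-hydrazinylidene-1,3-dimethoxy-6-[(4-methoxyphenyl)methoxy]-8-(propan-2-yloxy)-10,11-dihydro-5H-dibenzo[a,d][7]annulene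
Product: 22 trans furan 1 tetracycle (5R,2'R,11R; 8-isopropoxy), via diazo compound 20 (not isolated), via cis furan 1 tetracycle 21 (not isolated)
Conditions: MnO2, CH2Cl2, rt, filter; Rh2(PTAD)4 (1 mol%, enantiomer chosen for the 5R configuration of 21), CH2Cl2, −40 °C → rt; then CF3CO2H, 0 °C → rt
Reagents that add atoms: none
Why: MnO2 dehydrogenates the hydrazone to the diaryldiazomethane 20, which loses N2 on the dirhodium tetracarboxylate to give a donor/donor carbene whose carbon is C-5 of the seven-membered ring. The carbene takes a hydride from the benzylic CH2 on O-6 and the C-5–C-2' bond closes at once, a 1,5-C–H insertion that forms the five-membered furan 1; the closest known reaction is the enantioselective dirhodium donor/donor carbene insertion into benzyl ether C–H bonds that gives 2,3-diaryl-2,3-dihydrobenzofurans from acyclic diaryl hydrazones. C-5 is set by the chiral carboxylate ligands, which shield one face of the carbene, and the catalyst antipode is the one whose preference agrees with the bias of the existing C-11 centre across the ring. C-2' is formed with H-2' cis to H-5 (21) and is then equilibrated by CF3CO2H through the ring-opened 4-methoxybenzylic cation to the more stable trans isomer 22, so it is under thermodynamic control. The step needs site selectivity among C–H bonds, and the substrate secures it: the only other C–H bonds near the carbene, at C-10 and C-11, could only close strained four-membered rings, while the 4-methoxyphenyl group makes the ether C–H the most hydridic one.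

Step 12
Reactants: 22 trans furan 1 tetracycle (5R,2'R,11R; 8-isopropoxy)
Product: 23 trans furan 1 tetracycle 8-phenol (5R,2'R,11R)
Conditions: BCl3 (3 equiv), CH2Cl2, −78 → 0 °C; then H2O
Reagents that add atoms: none
Why: BCl3 cleaves aryl isopropyl ethers at temperatures where aryl methyl ethers survive, and if the benzylic C–O bond of furan 1 ionises it can only reclose to the trans isomer already present.

Step 13
Reactants: 23 trans furan 1 tetracycle 8-phenol (5R,2'R,11R)
Product: 24 9-formyl 8-phenol of the furan 1 tetracycle (5R,2'R,11R)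
Conditions: MgCl2, Et3N, (CH2O)n, THF, 65 °C; then 1 M HCl
Reagents that add atoms: formaldehyde (as paraformaldehyde), C=O
Why: Magnesium-mediated ortho-formylation of a phenol (Casnati–Skattebøl reaction): formaldehyde is delivered within the magnesium phenoxide to an ortho carbon, expected at C-9 because this position is para to O-6 as in orcinol-type phenols, and a second formaldehyde oxidises the benzylic alkoxide, so the other electron-rich rings stay untouched.

Step 14
Reactants: 24 9-formyl 8-phenol of the furan 1 tetracycle (5R,2'R,11R); 25 (2,4-dimethoxyphenyl)methanol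
Product: 26 9-formyl 8-[(2,4-dimethoxyphenyl)methyl] ether of the furan 1 tetracycle (5R,2'R,11R)
Conditions: PPh3, DIAD, THF, 0 °C → rt
Reagents that add atoms: none
Why: Mitsunobu etherification of the acidic salicylaldehyde phenol with the benzylic alcohol installs the second C–H insertion handle without recourse to the unstable 2,4-dimethoxybenzyl halides.

Step 15
Reactants: 26 9-formyl 8-[(2,4-dimethoxyphenyl)methyl] ether of the furan 1 tetracycle (5R,2'R,11R); 27 (3,5-dimethoxyphenyl)magnesium chloride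
Product: 29 9-(3,5-dimethoxybenzoyl) 8-[(2,4-dimethoxyphenyl)methyl] ether of the furan 1 tetracycle (5R,2'R,11R), via magnesium alkoxide 28 (not isolated)
Conditions: THF, −78 → 0 °C; then 1,1'-(azodicarbonyl)dipiperidine, rt
Reagents that add atoms: none
Why: Addition of the aryl Grignard reagent to the aldehyde gives magnesium alkoxide 28, which is oxidised in the same flask by hydride transfer to the azodicarboxamide (Mukaiyama oxidation), so the diaryl ketone is reached without isolating the acid-sensitive diaryl carbinol.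

Step 16
Reactants: 29 9-(3,5-dimethoxybenzoyl) 8-[(2,4-dimethoxyphenyl)methyl] ether of the furan 1 tetracycle (5R,2'R,11R)
Product: 30 hydrazone of ketone 29
Conditions: N2H4·H2O (large excess), AcOH (cat.), n-BuOH, 120 °C (sealed tube)
Reagents that add atoms: hydrazine (as the hydrate), NN
Why: Hydrazone formation as in step 10, on a ketone whose ring A side carries two ortho substituents, which is why a higher temperature and a larger excess of hydrazine are planned.

Step 17
Reactants: 30 hydrazone of ketone 29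
Product: 33 nonamethyl ether of the target (5R,2'R,11R,3''S,2''S), via diazo compound 31 (not isolated), via cis furan 2 isomer 32 (not isolated)
Conditions: MnO2, CH2Cl2, rt, filter; Rh2(PTAD)4 (1 mol%, enantiomer chosen for the 3''S configuration of 32), CH2Cl2, −40 °C → rt; then CF3CO2H (0.2 equiv), 0 °C
Reagents that add atoms: none
Why: Dirhodium donor/donor carbene 1,5-insertion into a benzyl ether C–H bond with an acyclic diaryl carbene, the substrate type for which this reaction is established: the ligands of Rh2(PTAD)4 select the carbene face and set C-3'' as (S), C-2'' forms cis (32) and is brought to trans by a trace of acid through the 2,4-dimethoxybenzylic cation, and insertion at C-11 is not expected because it would give a bridged ring.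

Step 18
Reactants: 33 nonamethyl ether of the target (5R,2'R,11R,3''S,2''S)
Product: 34 CNP0283541.1 (5R,2'R,11R,3''S,2''S)
Conditions: BBr3 (excess), CH2Cl2, −78 °C → rt; then MeOH, H2O
Reagents that add atoms: none
Why: Lewis acid cleavage of all nine aryl methyl ethers with BBr3, under which any reversible opening of the two dihydrofurans can only return the trans isomers already in place.

**Compound list**

1 | methyl 2-formyl-3,5-dimethoxybenzoate | COC(=O)c1cc(OC)cc(OC)c1C=O | starting material
2 | tert-butyl (triphenylphosphoranylidene)acetate | CC(C)(C)OC(=O)C=P(c1ccccc1)(c1ccccc1)c1ccccc1 | starting material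
3 | methyl 2-[(1E)-3-tert-butoxy-3-oxoprop-1-en-1-yl]-3,5-dimethoxybenzoate | COC(=O)c1cc(OC)cc(OC)c1/C=C/C(=O)OC(C)(C)C | intermediate
4 | (2,4-dimethoxyphenyl)boronic acid | COc1ccc(B(O)O)c(OC)c1 | starting material
5 | methyl 2-[(1R)-3-tert-butoxy-1-(2,4-dimethoxyphenyl)-3-oxopropyl]-3,5-dimethoxybenzoate | COC(=O)c1cc(OC)cc(OC)c1[C@@H](c1ccc(OC)cc1OC)CC(=O)OC(C)(C)C | intermediate
6 | (3R)-3-(2,4-dimethoxyphenyl)-3-[2,4-dimethoxy-6-(methoxycarbonyl)phenyl]propanoic acid | COC(=O)c1cc(OC)cc(OC)c1[C@@H](c1ccc(OC)cc1OC)CC(=O)O | intermediate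
7 | 1,3-di(propan-2-yloxy)benzene | CC(C)Oc1cccc(OC(C)C)c1 | starting material
8 | bis(pinacolato)diboron | CC1(C)OB(OC1(C)C)B1OC(C)(C)C(C)(C)O1 | starting material
9 | pinacol boronate: 2-[3,5-di(propan-2-yloxy)phenyl]-4,4,5,5-tetramethyl-1,3,2-dioxaborolane | CC(C)Oc1cc(OC(C)C)cc(c1)B1OC(C)(C)C(C)(C)O1 | intermediate
10 | [3,5-di(propan-2-yloxy)phenyl]boronic acid | CC(C)Oc1cc(OC(C)C)cc(B(O)O)c1 | intermediate
11 | N-hydroxytetrachlorophthalimide (4,5,6,7-tetrachloro-2-hydroxyisoindoline-1,3-dione) | ON1C(=O)c2c(Cl)c(Cl)c(Cl)c(Cl)c2C1=O | starting material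
12 | redox-active ester: 4,5,6,7-tetrachloro-1,3-dioxoisoindolin-2-yl (3R)-3-(2,4-dimethoxyphenyl)-3-[2,4-dimethoxy-6-(methoxycarbonyl)phenyl]propanoate | COC(=O)c1cc(OC)cc(OC)c1[C@@H](c1ccc(OC)cc1OC)CC(=O)ON1C(=O)c2c(Cl)c(Cl)c(Cl)c(Cl)c2C1=O | intermediate
13 | methyl 2-[(1R)-1-(2,4-dimethoxyphenyl)-2-[3,5-di(propan-2-yloxy)phenyl]ethyl]-3,5-dimethoxybenzoate | COC(=O)c1cc(OC)cc(OC)c1[C@@H](c1ccc(OC)cc1OC)Cc1cc(OC(C)C)cc(OC(C)C)c1 | intermediate
14 | 2-[(1R)-1-(2,4-dimethoxyphenyl)-2-[3,5-di(propan-2-yloxy)phenyl]ethyl]-3,5-dimethoxybenzoic acid | OC(=O)c1cc(OC)cc(OC)c1[C@@H](c1ccc(OC)cc1OC)Cc1cc(OC(C)C)cc(OC(C)C)c1 | intermediate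
15 | (11R)-11-(2,4-dimethoxyphenyl)-1,3-dimethoxy-6,8-di(propan-2-yloxy)-10,11-dihydro-5H-dibenzo[a,d][7]annulen-5-one | CC(C)Oc1cc(OC(C)C)cc2c1C(=O)c1cc(OC)cc(OC)c1[C@@H](c1ccc(OC)cc1OC)C2 | intermediate
16 | (11R)-11-(2,4-dimethoxyphenyl)-6-hydroxy-1,3-dimethoxy-8-(propan-2-yloxy)-10,11-dihydro-5H-dibenzo[a,d][7]annulen-5-one | Oc1cc(OC(C)C)cc2c1C(=O)c1cc(OC)cc(OC)c1[C@@H](c1ccc(OC)cc1OC)C2 | intermediate
17 | 4-methoxybenzyl chloride | COc1ccc(CCl)cc1 | starting material
18 | (11R)-11-(2,4-dimethoxyphenyl)-1,3-dimethoxy-6-[(4-methoxyphenyl)methoxy]-8-(propan-2-yloxy)-10,11-dihydro-5H-dibenzo[a,d][7]annulen-5-one | COc1ccc(COc2cc(OC(C)C)cc3c2C(=O)c2cc(OC)cc(OC)c2[C@@H](c2ccc(OC)cc2OC)C3)cc1 | intermediate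
19 | (11R)-11-(2,4-dimethoxyphenyl)-5-hydrazinylidene-1,3-dimethoxy-6-[(4-methoxyphenyl)methoxy]-8-(propan-2-yloxy)-10,11-dihydro-5H-dibenzo[a,d][7]annulene (C=N geometry open) | COc1ccc(COc2cc(OC(C)C)cc3c2C(=NN)c2cc(OC)cc(OC)c2[C@@H](c2ccc(OC)cc2OC)C3)cc1 | intermediate
20 | diazo compound: (11R)-5-diazo-11-(2,4-dimethoxyphenyl)-1,3-dimethoxy-6-[(4-methoxyphenyl)methoxy]-8-(propan-2-yloxy)-10,11-dihydro-5H-dibenzo[a,d][7]annulene | COc1ccc(COc2cc(OC(C)C)cc3c2C(=[N+]=[N-])c2cc(OC)cc(OC)c2[C@@H](c2ccc(OC)cc2OC)C3)cc1 | intermediate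
21 | cis furan 1 tetracycle: as 22 but (2'S), H-5 and H-2' cis | COc1ccc([C@H]2Oc3cc(OC(C)C)cc4c3[C@H]2c2cc(OC)cc(OC)c2[C@@H](c2ccc(OC)cc2OC)C4)cc1 | intermediate
22 | trans furan 1 tetracycle: (5R,11R)-11-(2,4-dimethoxyphenyl)-1,3-dimethoxy-8-(propan-2-yloxy)-10,11-dihydro-5H-dibenzo[a,d][7]annulene in which C-5 and O-6 are joined by C-2'H(4-methoxyphenyl), (2'R); H-5 and H-2' trans, H-5 on the face of the 11-aryl group | COc1ccc([C@@H]2Oc3cc(OC(C)C)cc4c3[C@H]2c2cc(OC)cc(OC)c2[C@@H](c2ccc(OC)cc2OC)C4)cc1 | intermediate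
23 | trans furan 1 tetracycle 8-phenol: 22 with 8-hydroxy in place of 8-(propan-2-yloxy), (5R,2'R,11R) | COc1ccc([C@@H]2Oc3cc(O)cc4c3[C@H]2c2cc(OC)cc(OC)c2[C@@H](c2ccc(OC)cc2OC)C4)cc1 | intermediate
24 | 9-formyl 8-phenol: 23 with a formyl group on C-9, (5R,2'R,11R) | COc1ccc([C@@H]2Oc3cc(O)c(C=O)c4c3[C@H]2c2cc(OC)cc(OC)c2[C@@H](c2ccc(OC)cc2OC)C4)cc1 | intermediate
25 | (2,4-dimethoxyphenyl)methanol | COc1ccc(CO)c(OC)c1 | starting material
26 | 9-formyl 8-ether: 24 with the 8-hydroxy group as its (2,4-dimethoxyphenyl)methyl ether, (5R,2'R,11R) | COc1ccc([C@@H]2Oc3cc(OCc5ccc(OC)cc5OC)c(C=O)c4c3[C@H]2c2cc(OC)cc(OC)c2[C@@H](c2ccc(OC)cc2OC)C4)cc1 | intermediate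
27 | (3,5-dimethoxyphenyl)magnesium chloride | COc1cc(OC)cc([Mg]Cl)c1 | starting material
28 | magnesium alkoxide: 26 with C-9 carrying CH(OMgCl)(3,5-dimethoxyphenyl) in place of formyl, carbinol centre unassigned, (5R,2'R,11R) | COc1ccc([C@@H]2Oc3cc(OCc5ccc(OC)cc5OC)c(C(O[Mg]Cl)c5cc(OC)cc(OC)c5)c4c3[C@H]2c2cc(OC)cc(OC)c2[C@@H](c2ccc(OC)cc2OC)C4)cc1 | intermediate
29 | diaryl ketone: 26 with C-9 carrying a 3,5-dimethoxybenzoyl group in place of formyl, (5R,2'R,11R) | COc1ccc([C@@H]2Oc3cc(OCc5ccc(OC)cc5OC)c(C(=O)c5cc(OC)cc(OC)c5)c4c3[C@H]2c2cc(OC)cc(OC)c2[C@@H](c2ccc(OC)cc2OC)C4)cc1 | intermediate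
30 | hydrazone of ketone 29 (C=N geometry open), (5R,2'R,11R) | COc1ccc([C@@H]2Oc3cc(OCc5ccc(OC)cc5OC)c(C(=NN)c5cc(OC)cc(OC)c5)c4c3[C@H]2c2cc(OC)cc(OC)c2[C@@H](c2ccc(OC)cc2OC)C4)cc1 | intermediate
31 | diazo compound from 30: C-9 carries C(=N2)(3,5-dimethoxyphenyl), (5R,2'R,11R) | COc1ccc([C@@H]2Oc3cc(OCc5ccc(OC)cc5OC)c(C(=[N+]=[N-])c5cc(OC)cc(OC)c5)c4c3[C@H]2c2cc(OC)cc(OC)c2[C@@H](c2ccc(OC)cc2OC)C4)cc1 | intermediate
32 | cis furan 2 isomer: as 33 but (2''R), H-3'' and H-2'' cis | COc1ccc([C@@H]2Oc3cc4c(c5c3[C@H]2c2cc(OC)cc(OC)c2[C@@H](c2ccc(OC)cc2OC)C5)[C@H](c2cc(OC)cc(OC)c2)[C@H](c2ccc(OC)cc2OC)O4)cc1 | intermediate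
33 | nonamethyl ether of the target: furan 1 tetracycle (5R,2'R,11R) in which C-9 and O-8 are joined by C-3''H(3,5-dimethoxyphenyl)–C-2''H(2,4-dimethoxyphenyl), (3''S,2''S); H-3'' and H-2'' trans | COc1ccc([C@@H]2Oc3cc4c(c5c3[C@H]2c2cc(OC)cc(OC)c2[C@@H](c2ccc(OC)cc2OC)C5)[C@H](c2cc(OC)cc(OC)c2)[C@@H](c2ccc(OC)cc2OC)O4)cc1 | intermediate
34 | CNP0283541.1: 33 with all nine methoxy groups as hydroxy groups, (5R,2'R,11R,3''S,2''S) | Oc1ccc([C@@H]2Oc3cc4c(c5c3[C@H]2c2cc(O)cc(O)c2[C@@H](c2ccc(O)cc2O)C5)[C@H](c2cc(O)cc(O)c2)[C@@H](c2ccc(O)cc2O)O4)cc1 | target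

**Step count and risks**

Total: 18 steps. Longest linear sequence: 17 steps (steps 1–3 and 5–18; step 4 is a one-step branch).

Step 11 (key step). What may go wrong: the ring-bound carbene may show poor facial selectivity at C-5 if the catalyst and the C-11 centre are mismatched, or the hindered diazo compound may couple to the azine before it meets the catalyst. Fallback, from 15 and back at 23: furan 1 is built without a carbene. Corey–Chaykovsky methylenation of ketone 15 with dimethylsulfonium methylide would give the spiro-epoxide F1. ZnI2 would rearrange it (Meinwald rearrangement) to the C-5 carbaldehyde F2, whose C-5 centre is enolisable; it would be equilibrated to the more stable epimer and purified. 4-Methoxyphenylmagnesium bromide would give the carbinol F3. BCl3 would then cleave both isopropyl ethers and ionise the benzylic alcohol, and the C-6 phenol would close furan 1 trans, which is phenol 23. In this variant C-5 rests on equilibration and separation, not on a catalyst.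

Step 16. What may go wrong: condensation may stall because the carbonyl is shielded by the benzyloxy group on C-8 and the C-10 methylene, and forcing may reduce the hydrazone or cleave the benzyl ether. Fallback, from 29 and back at 30: the ketone would be condensed with 1,2-bis(tert-butyldimethylsilyl)hydrazine under Sc(OTf)3 catalysis, a condensation driven by loss of the silanol and known to reach hindered ketones, to give the N-silyl hydrazone F4. Bu4NF would then free hydrazone 30.

Step 18. What may go wrong: ionisation of the benzylic C–O bonds of the two dihydrofurans by the Lewis acid, followed by elimination or Friedel–Crafts capture of the cations, and incomplete cleavage of nine ethers. Fallback, from 33 and back at 34: nucleophilic demethylation with NaSEt in DMF at 130 °C, an SN2 attack on the methyl groups under basic conditions that does not ionise the dihydrofurans; it passes through no new isolated compound.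

**Further compounds**

F1 | step 11 | spiro-epoxide: (11R)-11-(2,4-dimethoxyphenyl)-1,3-dimethoxy-6,8-di(propan-2-yloxy)-10,11-dihydrospiro[dibenzo[a,d][7]annulene-5,2'-oxirane], spiro centre unassigned | CC(C)Oc1cc(OC(C)C)cc2c1C1(CO1)c1cc(OC)cc(OC)c1[C@@H](c1ccc(OC)cc1OC)C2
F2 | step 11 | C-5 carbaldehyde: (5R,11R)-11-(2,4-dimethoxyphenyl)-1,3-dimethoxy-6,8-di(propan-2-yloxy)-10,11-dihydro-5H-dibenzo[a,d][7]annulene-5-carbaldehyde | CC(C)Oc1cc(OC(C)C)cc2c1[C@H](C=O)c1cc(OC)cc(OC)c1[C@@H](c1ccc(OC)cc1OC)C2
F3 | step 11 | carbinol: (4-methoxyphenyl)[(5R,11R)-11-(2,4-dimethoxyphenyl)-1,3-dimethoxy-6,8-di(propan-2-yloxy)-10,11-dihydro-5H-dibenzo[a,d][7]annulen-5-yl]methanol, carbinol centre unassigned | CC(C)Oc1cc(OC(C)C)cc2c1[C@H](C(O)c1ccc(OC)cc1)c1cc(OC)cc(OC)c1[C@@H](c1ccc(OC)cc1OC)C2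
F4 | step 16 | N-silyl hydrazone: N-(tert-butyldimethylsilyl) hydrazone of ketone 29, (5R,2'R,11R) | COc1ccc([C@@H]2Oc3cc(OCc5ccc(OC)cc5OC)c(C(=NN[Si](C)(C)C(C)(C)C)c5cc(OC)cc(OC)c5)c4c3[C@H]2c2cc(OC)cc(OC)c2[C@@H](c2ccc(OC)cc2OC)C4)cc1
F0 | step 18 | none | none
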